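**Plan**

1. Retrosynthesis: the C3 CH2OH is traced back to an ester and the C2–H/C3–H pair to the C2=C3 bond of an ethyl 2-aryl-4,5-dihydrofuran-3-carboxylate. O1–C5 is then cut, which folds C5 back onto C3 as the ring CH2 of a 1-aroylcyclopropane-1-carboxylate. The two cyclopropane bonds at the quaternary carbon are cut to a β-keto ester and a chiral 1,2-bis-electrophile, and the ring B–CH2 bond to an aryl Grignard reagent and glycidol.
2. Enabling feature: in the tetrahydrofuran (O1; C2 bearing ring A = 3,4,5-trimethoxyphenyl; C3 bearing CH2OH; C4 bearing the 2,4,5-trimethoxybenzyl group of ring B; C5H2), the unsubstituted O1–C5H2 unit beside benzyl-bearing C4 is what an acylcyclopropane delivers when opened at its ring CH2, and the cis C2/C3 pair is a masked tetrasubstituted enol ether C2=C3.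
3. Forward: ring B Grignard reagent + (S)-glycidol → (R)-diol → cyclic sulfate → double C-alkylation of the ring A β-keto ester (cyclopropane) → ring expansion to the dihydrofuran (the only ring of the target) → hydrogenation → ester reduction.
4. Stereochemistry: C4 comes from (S)-glycidol (one inversion in the cyclopropane closure, untouched in the ring expansion). C2 and C3 are set together by syn hydrogenation on the face away from the C4 benzyl group, giving the all-cis (2R,3R,4R) array.

Key step: step 4

Remark 1: the carbinol centre is taken from (S)-glycidol and not from an asymmetric dihydroxylation of the allylarene, because monosubstituted allylarenes are a weak substrate class for osmium-catalysed dihydroxylation and the target is required as a single enantiomer.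
Remark 2: C1 of cyclopropane 9 is drawn as (1R,2S) (aroyl trans to the benzyl group); a C1 epimer, if formed, is carried along, since C1 becomes sp2 in step 4.

**Route**

Step 1
Reactants: 1 1-bromo-2,4,5-trimethoxybenzene; 2 (S)-glycidol
Product: 4 (R)-3-(2,4,5-trimethoxyphenyl)propane-1,2-diol, via Grignard reagent 3 (not isolated)
Conditions: 1 (2.4 equiv), Mg, THF, reflux; then CuI (10 mol%), 2 (1.0 equiv), THF, −30 → 0 °C; cold 1 M HCl work-up
Reagents that add atoms: none
Why: Copper-catalysed SN2 opening of the epoxide by the aryl Grignard reagent occurs at the terminal CH2 of the magnesium alkoxide of 2 (whose Payne rearrangement is degenerate), so the existing stereocentre is carried over untouched and is (R) in 4 only because the CIP priorities change.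

Step 2
Reactants: 4 (R)-3-(2,4,5-trimethoxyphenyl)propane-1,2-diol
Product: 6 (4R)-4-(2,4,5-trimethoxybenzyl)-1,3,2-dioxathiolane 2,2-dioxide, via cyclic sulfite 5 (not isolated)
Conditions: SOCl2, Et3N, CH2Cl2, 0 °C; then RuCl3·3H2O (0.5 mol%), NaIO4 (1.3 equiv), MeCN/H2O, 0 °C, 15 min
Reagents that add atoms: thionyl chloride, O=S(Cl)Cl; sodium periodate, [Na+].[O-]I(=O)(=O)=O
Why: In this cyclic sulfite–cyclic sulfate sequence the diol condenses with SOCl2 and the sulfite is then oxidised at sulfur by catalytic RuO4 within minutes at 0 °C, far faster than RuO4 attacks the electron-rich ring B, while the carbinol centre is not involved and stays (R).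

Step 3
Reactants: 6 (4R)-4-(2,4,5-trimethoxybenzyl)-1,3,2-dioxathiolane 2,2-dioxide; 7 ethyl 3-oxo-3-(3,4,5-trimethoxyphenyl)propanoate
Product: 9 ethyl (1R,2S)-1-(3,4,5-trimethoxybenzoyl)-2-(2,4,5-trimethoxybenzyl)cyclopropane-1-carboxylate, via acyclic sulfate monoester 8 (not isolated)
Conditions: NaH (2.2 equiv), DME, 0 °C → rt, then 80 °C
Reagents that add atoms: none
Why: Double C-alkylation of the chelated sodium enolate of 7: SN2 attack at the primary carbon of 6 gives sulfate 8, whose enolate closes the cyclopropane by 3-exo-tet displacement of the secondary sulfate with inversion, turning the (R)-carbinol carbon into the (S)-configured benzyl-bearing ring carbon, and the weakly polar solvent with a sodium counter-ion keeps the U-shaped chelate that favours C- over O-alkylation.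

Step 4
Reactants: 9 ethyl (1R,2S)-1-(3,4,5-trimethoxybenzoyl)-2-(2,4,5-trimethoxybenzyl)cyclopropane-1-carboxylate
Product: 11 ethyl (4R)-2-(3,4,5-trimethoxyphenyl)-4-(2,4,5-trimethoxybenzyl)-4,5-dihydrofuran-3-carboxylate, via ammonium enolate zwitterion 10 (not isolated)
Conditions: DABCO (30 mol%), DMSO, 120 °C, N2
Reagents that add atoms: none
Why: DABCO attacks the unsubstituted ring CH2 of the doubly activated cyclopropane in an SN2 homoconjugate opening that breaks the C1–CH2 bond and gives the ammonium keto-ester enolate 10, whose ketone oxygen then displaces DABCO at the same carbon to form O1–C5 and return the catalyst. The closest known reaction type is the DABCO-catalysed Cloke–Wilson rearrangement of 1-acylcyclopropane-1-carboxylates, and the regiochemical logic is that of the iodide-catalysed Heine isomerisation of N-acylaziridines, where the nucleophile enters and leaves at the less substituted carbon. The dihydrofuran ring closes by 5-exo-tet O-alkylation; the competing 3-exo-tet C-alkylation only returns 9, so the strain-free conjugated enol ether should accumulate. No stereocentre is created: the benzyl-bearing carbon is never a reaction centre and becomes C4 with unchanged geometry (R by the CIP rules), while C1 of 9 is erased as it becomes sp2. The selectivity required is attack at CH2 and not at the benzyl-bearing CH, and it is secured by working without any Lewis or Brønsted acid (no cationic character in the opening), by the steric demand of a tertiary amine toward a secondary, β-branched carbon, and by the absence of any cation-stabilising group directly on that carbon.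

Step 5
Reactants: 11 ethyl (4R)-2-(3,4,5-trimethoxyphenyl)-4-(2,4,5-trimethoxybenzyl)-4,5-dihydrofuran-3-carboxylate
Product: 12 ethyl (2R,3S,4R)-2-(3,4,5-trimethoxyphenyl)-4-(2,4,5-trimethoxybenzyl)tetrahydrofuran-3-carboxylate
Conditions: H2 (10 bar), 5% Rh/Al2O3, EtOAc, rt
Reagents that add atoms: none
Why: Heterogeneous syn hydrogenation of the tetrasubstituted enol ether is expected on the face opposite the C4 benzyl group, which puts both new hydrogens trans to it and so sets C2 and C3 cis to each other and to C4, and Rh on alumina in a neutral solvent is chosen to spare the benzylic C2–O1 bond from hydrogenolysis.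

Step 6
Reactants: 12 ethyl (2R,3S,4R)-2-(3,4,5-trimethoxyphenyl)-4-(2,4,5-trimethoxybenzyl)tetrahydrofuran-3-carboxylate
Product: 13 [(2R,3R,4R)-2-(3,4,5-trimethoxyphenyl)-4-(2,4,5-trimethoxybenzyl)tetrahydrofuran-3-yl]methanol
Conditions: LiAlH4, THF, 0 °C; Fieser work-up
Reagents that add atoms: none
Why: Hydride reduction of the ester to the primary alcohol with LiAlH4 at 0 °C touches no stereocentre, and the fast, cold reduction leaves no time for epimerisation at C3 (the descriptor at C3 changes from S to R only through the CIP priorities).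

**Compound list**

1 | 1-bromo-2,4,5-trimethoxybenzene | COc1cc(OC)c(OC)cc1Br | starting material
2 | (S)-glycidol [(S)-oxiran-2-ylmethanol] | OC[C@H]1CO1 | starting material
3 | 2,4,5-trimethoxyphenylmagnesium bromide | COc1cc(OC)c(OC)cc1[Mg]Br | intermediate
4 | (R)-3-(2,4,5-trimethoxyphenyl)propane-1,2-diol | OC[C@H](O)Cc1cc(OC)c(OC)cc1OC | intermediate
5 | (4R)-4-(2,4,5-trimethoxybenzyl)-1,3,2-dioxathiolane 2-oxide (cyclic sulfite, both sulfur epimers) | O=S1OC[C@@H](Cc2cc(OC)c(OC)cc2OC)O1 | intermediate
6 | (4R)-4-(2,4,5-trimethoxybenzyl)-1,3,2-dioxathiolane 2,2-dioxide (cyclic sulfate) | O=S1(=O)OC[C@@H](Cc2cc(OC)c(OC)cc2OC)O1 | intermediate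
7 | ethyl 3-oxo-3-(3,4,5-trimethoxyphenyl)propanoate | CCOC(=O)CC(=O)c1cc(OC)c(OC)c(OC)c1 | starting material
8 | sodium (2S)-4-(ethoxycarbonyl)-5-oxo-1-(2,4,5-trimethoxyphenyl)-5-(3,4,5-trimethoxyphenyl)pentan-2-yl sulfate (both C4 epimers) | CCOC(=O)C(C[C@@H](Cc1cc(OC)c(OC)cc1OC)OS(=O)(=O)[O-])C(=O)c1cc(OC)c(OC)c(OC)c1.[Na+] | intermediate
9 | ethyl (1R,2S)-1-(3,4,5-trimethoxybenzoyl)-2-(2,4,5-trimethoxybenzyl)cyclopropane-1-carboxylate | CCOC(=O)[C@]1(C(=O)c2cc(OC)c(OC)c(OC)c2)C[C@@H]1Cc1cc(OC)c(OC)cc1OC | intermediate
10 | 1-[(2R)-3-(ethoxycarbonyl)-4-oxido-2-(2,4,5-trimethoxybenzyl)-4-(3,4,5-trimethoxyphenyl)but-3-en-1-yl]-4-aza-1-azoniabicyclo[2.2.2]octane (ammonium enolate zwitterion) | CCOC(=O)C(=C([O-])c1cc(OC)c(OC)c(OC)c1)[C@@H](Cc1cc(OC)c(OC)cc1OC)C[N+]12CCN(CC1)CC2 | intermediate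
11 | ethyl (4R)-2-(3,4,5-trimethoxyphenyl)-4-(2,4,5-trimethoxybenzyl)-4,5-dihydrofuran-3-carboxylate | CCOC(=O)C1=C(c2cc(OC)c(OC)c(OC)c2)OC[C@@H]1Cc1cc(OC)c(OC)cc1OC | intermediate
12 | ethyl (2R,3S,4R)-2-(3,4,5-trimethoxyphenyl)-4-(2,4,5-trimethoxybenzyl)tetrahydrofuran-3-carboxylate (all-cis) | COc1cc(OC)c(OC)cc1C[C@H]1CO[C@@H](c2cc(OC)c(OC)c(OC)c2)[C@H]1C(=O)OCC | intermediate
13 | [(2R,3R,4R)-2-(3,4,5-trimethoxyphenyl)-4-(2,4,5-trimethoxybenzyl)tetrahydrofuran-3-yl]methanol | COc1cc(OC)c(OC)cc1C[C@H]1CO[C@@H](c2cc(OC)c(OC)c(OC)c2)[C@H]1CO | target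

**Step count and risks**

Total steps: 6. Longest linear sequence: 6 steps (from 1 or 2 to 13).

Steps most likely to fail:

1. Step 4. The homoconjugate opening may lose regiocontrol, with the nucleophile entering at the benzyl-bearing carbon and the ring expansion then running to the 5-benzyl regioisomer, or turnover may be slow enough for Hofmann-type elimination from the ammonium intermediate to compete. Fallback: the ring expansion is carried out stepwise and stoichiometrically from 9. Sodium benzenethiolate (DMF, 25–50 °C), a strongly SN2-biased anionic nucleophile that reacts far below 120 °C, should open the ring at CH2 to give ethyl (3R)-2-(3,4,5-trimethoxybenzoyl)-4-(phenylsulfanyl)-3-(2,4,5-trimethoxybenzyl)butanoate F1. S-Methylation with MeOTf (CH2Cl2, 0 °C) gives the methyl(phenyl)sulfonium triflate F2. K2CO3 in MeCN then lets the enolate oxygen displace thioanisole by 5-exo-tet closure, as in the last stage of sulfonium-ylide dihydrofuran annulations, and the route is rejoined at 11; any C-closure only returns 9 for recycling.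

2. Step 3. O-Alkylation may compete with C-alkylation, either in the intermolecular step or in the ring closure (5-exo-tet attack of the enolate oxygen on the secondary sulfate), and E2 loss of the secondary sulfate toward the aryl-conjugated alkene may intervene. Fallback: from 6, the cyclopropane is built with diethyl malonate (NaH, DME, reflux), the standard partner of cyclic sulfates, for which O-alkylation is not an issue. This gives diethyl (2S)-2-(2,4,5-trimethoxybenzyl)cyclopropane-1,1-dicarboxylate F3. Selective saponification of the less hindered ester trans to the benzyl group (KOH, 1.0 equiv, EtOH, rt) gives (1R,2S)-1-(ethoxycarbonyl)-2-(2,4,5-trimethoxybenzyl)cyclopropane-1-carboxylic acid F4. Oxalyl chloride with catalytic DMF (CH2Cl2, 0 °C) gives ethyl (1S,2S)-1-(chlorocarbonyl)-2-(2,4,5-trimethoxybenzyl)cyclopropane-1-carboxylate F5. Acylation of 3,4,5-trimethoxyphenylmagnesium bromide with F5 under Fe(acac)3 catalysis (THF, −78 °C) then rejoins the route at 9, with the aroyl group trans to the benzyl group.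

3. Step 5. Reduction of the conjugated, tetrasubstituted enol ether may be slow, so that hydrogenolysis of the benzylic C2–O1 bond, partial saturation of the arenes, or erosion of face selectivity through alkene migration on the metal surface take over. Fallback: the order of the last two operations is reversed. From 11, DIBAL-H (CH2Cl2, −78 °C) reduces the ester to [(4R)-2-(3,4,5-trimethoxyphenyl)-4-(2,4,5-trimethoxybenzyl)-4,5-dihydrofuran-3-yl]methanol F6. Its now non-conjugated, electron-rich double bond is hydrogenated homogeneously with [Ir(cod)(PCy3)(py)]PF6 and H2 (1 atm, CH2Cl2, rt), a hydroxyl-assisted catalyst for hindered alkenes with no hydrogenolysis activity. The C4 benzyl group still shields one face, and the route is rejoined directly at 13.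

**Further compounds**

F1 | step 4 | ethyl (3R)-2-(3,4,5-trimethoxybenzoyl)-4-(phenylsulfanyl)-3-(2,4,5-trimethoxybenzyl)butanoate (both C2 epimers) | CCOC(=O)C(C(=O)c1cc(OC)c(OC)c(OC)c1)[C@@H](Cc1cc(OC)c(OC)cc1OC)CSc1ccccc1
F2 | step 4 | [(2R)-3-(ethoxycarbonyl)-4-oxo-2-(2,4,5-trimethoxybenzyl)-4-(3,4,5-trimethoxyphenyl)butyl](methyl)(phenyl)sulfonium trifluoromethanesulfonate | CCOC(=O)C(C(=O)c1cc(OC)c(OC)c(OC)c1)[C@@H](Cc1cc(OC)c(OC)cc1OC)C[S+](C)c1ccccc1.[O-]S(=O)(=O)C(F)(F)F
F3 | step 3 | diethyl (2S)-2-(2,4,5-trimethoxybenzyl)cyclopropane-1,1-dicarboxylate | CCOC(=O)C1(C(=O)OCC)C[C@@H]1Cc1cc(OC)c(OC)cc1OC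
F4 | step 3 | (1R,2S)-1-(ethoxycarbonyl)-2-(2,4,5-trimethoxybenzyl)cyclopropane-1-carboxylic acid | CCOC(=O)[C@]1(C(=O)O)C[C@@H]1Cc1cc(OC)c(OC)cc1OC
F5 | step 3 | ethyl (1S,2S)-1-(chlorocarbonyl)-2-(2,4,5-trimethoxybenzyl)cyclopropane-1-carboxylate | CCOC(=O)[C@]1(C(=O)Cl)C[C@@H]1Cc1cc(OC)c(OC)cc1OC
F6 | step 5 | [(4R)-2-(3,4,5-trimethoxyphenyl)-4-(2,4,5-trimethoxybenzyl)-4,5-dihydrofuran-3-yl]methanol | OCC1=C(c2cc(OC)c(OC)c(OC)c2)OC[C@@H]1Cc1cc(OC)c(OC)cc1OC
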